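**Remark on the chemistry (assumption):** the C3'–C8'' biaryl axis carries no descriptor in the target and is treated as configurationally unassigned, so no atroposelection is attempted.

## Analysis of the target

The target 26 is a 3',8''-linked biflavone of the amentoflavone type. Flavone 1 is a 5,7-dihydroxy-2-aryl-4H-chromen-4-one whose ring B (C1'–C6') has a hydroxyl at C4' and is bonded through C3' to C8'' of flavone 2. Flavone 2 is a 5''-hydroxy-2''-(4-hydroxyphenyl)chromen-4-one whose C7'' oxygen is a 3-methylbut-2-enyl (prenyl) ether. There is no stereocentre; the only possible stereogenic element is the C3'–C8'' axis, flanked by the oxygens on C4', C7'' and C8a''. The sensitive groups are the prenyl aryl ether (protic and Lewis acids, hydrogenation, zerovalent palladium with nucleophiles), the two pyranones (attack of hydroxide or alkoxide at C2 and C2'' with ring opening) and five free phenols. The main difficulty is that only one of six phenolic oxygens, O7'', is alkylated while its near twin O7 in flavone 1 stays free, so selective alkylation of the hexaol at the end is not realistic. A second difficulty is the congested C3'–C8'' bond. The strategy rests on ring A'' of flavone 2: the oxygen-bearing carbons C8a'' and C7'' are the two neighbours of C8'' and lie ortho and para to C4a'', which carries the C4'' ketone. Both C–O bonds can therefore come from C–F bonds of a 2,6-difluoroaryl unit that is symmetric about the biaryl bond. The ortho fluorine is taken by the pyranone oxygen O1'' and the para fluorine by the prenyl alkoxide.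

## Retrosynthetic reasoning

**26 to 25.** Only three O–CH2OMe acetal bonds (at O4', O5'' and O4''') are cut. Acetal ethers are chosen because they survive every organometallic and basic step and come off under conditions mild enough for the allylic ether.

**25 to 20 and 23.** The pyranone of flavone 1 is cut at C4–C4a, C3–C4 and O1–C2. In the forward sense ring A of flavone 1 comes from the iodo triacetate 23, C4 from a carbonyl carbon inserted under palladium catalysis, and C2/C3 from the terminal alkyne 20. Building flavone 1 last keeps its electrophilic pyranone out of all strongly basic steps. Compound 23 is symmetric, so either ortho oxygen can close the ring and there is no regiochemical question; it comes from 21 through 22 by iodination and acetylation.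

**20 to 19 to 18.** The C1'–C(sp) bond is cut. The aryl bromide of 18, carried unchanged from 3, is the handle for a Sonogashira coupling followed by desilylation.

**18 to 16 and 17.** The C7''–O bond is cut. The forward reaction is a displacement of the fluorine para to C4a'' by the alkoxide of 17. The alkylated oxygen is thus marked by never having been a phenol. The step is placed directly after ring closure, when every phenol is still masked (a phenoxide on ring A'' would shut the substitution down). It also comes before the palladium steps, whose secondary amines could compete for the C–F bond.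

**16 to 15 (key disconnection).** The O1''–C8a'' bond is cut. The forward step is an intramolecular substitution of the fluorine ortho to the aroyl group by the enolate oxygen of the 1,3-diketone 15. A cut at O1''–C2'' would require a free phenol at C8a'' and hence a way to tell it from the oxygen at C7''; the C–F route needs no such differentiation.

**15 to 10 and 13 (through 14).** The C2''–C3'' bond is cut, a Claisen-type C-acylation of the methyl ketone 10. The acyl donor 14 is an activated amide and not an ester, so no alkoxide is released next to two activated fluorines. Acid 13 comes from 11 through 12.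

**10 to 7.** The C4a''–C4'' bond is cut. The forward step is deprotonation of 7 between a fluorine and the acetal ether, then acetylation. The two such positions of 7 are interchanged by rotation about the biaryl bond, so only one product is possible.

**7 to 2 and 4.** The C8''–C3' bond is cut while C8'' is flanked only by two small fluorines, the least hindered moment for this coupling. An arylzinc is used because 2,6-difluoroaryl boron reagents lose boron readily under base, and the iodide of 4 reacts ahead of its bromide. Compounds 2 and 4 come from the commercial phenols 1 and 3.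

## Alternatives that were turned down

**Alternative 1:** Ring A'' is built around the biaryl bond by a benzannulation.
- **Disconnection:** C8''–C8a'' and C6''–C7'' are cut, leading to the cyclobutenone A1 (C8a'', C4a'', C5'', C6'') and the aryl silyl ynol ether A2 (C8'' with ring B attached, and C7'' with its silyloxy group).
- **Forward key step:** thermal four-electron opening of A1 to a vinylketene, cycloaddition with the electron-rich alkyne of A2, a second four-electron opening and a six-electron closure give the phenol A3.
- **For:** the three oxygens of ring A'' in A3 are all different (free hydroxyl at C8a'', silyl ether at C7'', acetal at C5''), so the differentiation problem is solved at once. The hindered biaryl bond is never made by cross-coupling. The regiochemistry of the annulation is dependable.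
- **Against:** A3 still lacks C4''. An acyl group must go onto C4a'', between the hydroxyl and the acetal, while C6'' is about as activated. The pyranone and a silyl-to-prenyl exchange would follow, and both A1 and A2 need multistep preparation.
- **Comparison:** this route is at least as strong on oxygen differentiation and on the biaryl bond. The chosen route offers a purchased ring A'' with the pattern in place, a C4a'' acylation made unambiguous by symmetry (7 to 10), and fewer steps to the closed pyranone 16.

**Alternative 2:** Ring B is built by a Diels–Alder reaction and aromatised.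
- **Disconnection:** C1'–C2' and C5'–C6' are cut, giving the 2-silyloxy-3-arylbutadiene A4 (the diene sits on C8'' of a complete, prenylated flavone 2) and the 2-ethynylchromone A5 (flavone 1 without ring B).
- **Forward key step:** [4+2] addition and dehydrogenation of the cyclohexadiene in the same flask give the protected biflavone A6.
- **For:** it is the most convergent plan. Both pyranones are finished before the union, no biaryl coupling is needed, and the prenyl ether can come from a classical selective 7-O-alkylation of a 5,7-dihydroxyflavone.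
- **Against:** the silyloxy group at C4' and the aryl group at C3' sit on adjacent diene carbons and direct the acceptor to opposite ends, so the regiochemistry is not secured. The 2,3-disubstituted diene with a twisted, doubly ortho-substituted aryl group populates the reactive s-cis form poorly. A4 needs a four-carbon enone chain on the hindered C8'', which only moves the problem. The oxidant for aromatisation must spare the allylic ether.
- **Comparison:** stronger on convergence. The chosen route is longer in its linear sequence, but each regiochemical decision is fixed by symmetry or by a tether.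

**Alternative 3:** Ring A'' is closed on a pyranone in a biomimetic Claisen condensation.
- **Disconnection:** C4a''–C5'' is cut. The precursor A7 is a 2-aryl-4-pyranone whose C8a'' carries the chain C8''H(aryl)–C7''(=O)–C6''H2–C5''O2Me.
- **Forward key step:** base forms the extended enolate through C8'' and the pyranone, C4a'' attacks the ester, and enolisation gives the 5'',7''-diol A8.
- **For:** in A8 the hydrogen-bonded 5''-hydroxyl and the acidic 7''-hydroxyl are told apart by classical selective alkylation with a prenyl halide. That end game is better tested than displacing an aryl fluorine with an alkoxide.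
- **Against:** A7 is hard to reach, because C8'' is a tertiary carbon bearing ring B, a ketone and the pyranone. Its most acidic site is C6'', whose enolate is unproductive and deactivates the ester, so the wanted nucleophile must be formed as a dianion or under kinetic control. The C7'' ketone and O-acylation offer competing closures, and flavone 1 must endure the strong base.
- **Comparison:** stronger at the prenylation stage. The chosen route replaces phenol differentiation by a C–F bond and closes its ring in the only mode the tether allows, from a precursor (15) made in four linear steps.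

Key step: step 8

## Route

**Step 1**
Reactants: 1 4-bromo-3,5-difluorophenol
Product: 2 2-bromo-1,3-difluoro-5-(methoxymethoxy)benzene
Conditions: MOMCl, i-Pr2NEt, CH2Cl2, 0 °C→rt
Reagents that add atoms: chloromethyl methyl ether, COCCl
Why: O-alkylation of the phenol with an α-chloro ether (MOM protection); the acetal ether withstands the organometallic steps and later directs metalation.

**Step 2**
Reactants: 3 4-bromo-2-iodophenol
Product: 4 4-bromo-2-iodo-1-(methoxymethoxy)benzene
Conditions: MOMCl, i-Pr2NEt, CH2Cl2, 0 °C→rt
Reagents that add atoms: chloromethyl methyl ether, COCCl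
Why: MOM protection of the ring B phenol, which must not quench the arylzinc in step 3.

**Step 3**
Reactants: 2 2-bromo-1,3-difluoro-5-(methoxymethoxy)benzene; 4 4-bromo-2-iodo-1-(methoxymethoxy)benzene
Product: 7 5'-bromo-2,6-difluoro-2',4-bis(methoxymethoxy)-1,1'-biphenyl, via arylmagnesium chloride 5 (not isolated), via arylzinc chloride 6 (not isolated)
Conditions: i-PrMgCl·LiCl, THF, −20 °C; ZnCl2, −20 °C→rt; then 4, Pd(PPh3)4 (cat.), THF, 50 °C
Reagents that add atoms: none
Why: Br/Mg exchange is fast at the bromide flanked by two fluorines, transmetalation to zinc gives a reagent that neither eliminates to an aryne nor loses the metal as the boron analogue would, and the Negishi coupling under Pd(PPh3)4 takes the C–I bond of 4 ahead of its C–Br bond.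

**Step 4**
Reactants: 7 5'-bromo-2,6-difluoro-2',4-bis(methoxymethoxy)-1,1'-biphenyl
Product: 10 1-[5'-bromo-2,6-difluoro-2',4-bis(methoxymethoxy)-[1,1'-biphenyl]-3-yl]ethan-1-one, via aryllithium 8 (not isolated), via lithium hemiaminal adduct 9 (not isolated)
Conditions: LiN(i-Pr)2, THF, −78 °C; MeC(O)N(OMe)Me, −78→−30 °C; AcOH quench
Reagents that add atoms: N-methoxy-N-methylacetamide, CC(=O)N(C)OC
Why: directed ortho-metalation at the proton between fluorine and the acetal ether, the most acidic one; the two such positions are equivalent by rotation about the biaryl bond and the amide base does not exchange the aryl bromide; Weinreb acylation stops at the chelated adduct 9, which releases the ketone only on quench.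

**Step 5**
Reactants: 11 methyl 4-hydroxybenzoate
Product: 12 methyl 4-(methoxymethoxy)benzoate
Conditions: MOMCl, i-Pr2NEt, CH2Cl2, 0 °C→rt
Reagents that add atoms: chloromethyl methyl ether, COCCl
Why: MOM protection of the phenol that becomes O4''' of flavone 2.

**Step 6**
Reactants: 12 methyl 4-(methoxymethoxy)benzoate
Product: 13 4-(methoxymethoxy)benzoic acid
Conditions: LiOH, THF/MeOH/H2O, rt; then aq. HCl to pH 4, 0 °C
Reagents that add atoms: lithium hydroxide, [Li+].[OH-]
Why: ester saponification; acidification only to pH 4 in the cold leaves the aryl acetal ether intact.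

**Step 7**
Reactants: 13 4-(methoxymethoxy)benzoic acid; 10 1-[5'-bromo-2,6-difluoro-2',4-bis(methoxymethoxy)-[1,1'-biphenyl]-3-yl]ethan-1-one
Product: 15 1-[5'-bromo-2,6-difluoro-2',4-bis(methoxymethoxy)-[1,1'-biphenyl]-3-yl]-3-[4-(methoxymethoxy)phenyl]propane-1,3-dione, via acyl imidazole 14 (not isolated)
Conditions: 13, CDI, THF, rt; 10, LiN(SiMe3)2 (excess), THF, −78 °C; combine, −78→0 °C; AcOH quench
Reagents that add atoms: none
Why: Claisen-type C-acylation of the lithium enolate of 10 by an acyl imidazole; the leaving group is an imidazolide and not an alkoxide, so nothing nucleophilic is released beside the two activated fluorines, and the excess base covers the acidic product and the imidazole from the activation.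

**Step 8**
Reactants: 15 1-[5'-bromo-2,6-difluoro-2',4-bis(methoxymethoxy)-[1,1'-biphenyl]-3-yl]-3-[4-(methoxymethoxy)phenyl]propane-1,3-dione
Product: 16 8-[5-bromo-2-(methoxymethoxy)phenyl]-7-fluoro-5-(methoxymethoxy)-2-[4-(methoxymethoxy)phenyl]-4H-chromen-4-one
Conditions: K2CO3, DMSO (dilute), 50 °C
Reagents that add atoms: none
Why: K2CO3 converts the 1,3-diketone of 15 into its delocalised potassium enolate. The enolate oxygen on the carbon that bears the 4-(methoxymethoxy)phenyl group adds to C8a'', the fluorine-bearing carbon ortho to the aroyl carbon C4a'', to give an anionic σ-adduct whose charge is taken up by the C4'' carbonyl, and loss of fluoride restores the arene (addition–elimination SNAr). The closest known reaction type is the base-mediated intramolecular O-arylation of 1-(2-fluoroaryl)-1,3-diketones to chromones and flavones. The pyranone closes as a six-membered ring by attack on an sp2 carbon with fluoride leaving from outside the ring: 6-exo-trig when counted on the C8a''=C8'' bond, 6-endo-trig when counted on the carbonyl-conjugated C4a''=C8a'' bond that carries the charge, and both are favoured closures. No stereocentre is formed. The step needs C8a''–F to react while C7''–F stays, and O-attack rather than C-attack: only the ortho fluorine is within reach of the tethered enolate, attack through the central carbon or the other oxygen would give a four-membered ring, and the para fluorine can only be attacked intermolecularly, which dilution and the weak nucleophilicity of a diketonate keep slow. The C5'' acetal oxygen is meta to C8a'' and does not push electron density onto the reacting carbon, and the aryl bromide and the three acetal ethers are inert to carbonate.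

**Step 9**
Reactants: 16 8-[5-bromo-2-(methoxymethoxy)phenyl]-7-fluoro-5-(methoxymethoxy)-2-[4-(methoxymethoxy)phenyl]-4H-chromen-4-one; 17 3-methylbut-2-en-1-ol
Product: 18 8-[5-bromo-2-(methoxymethoxy)phenyl]-5-(methoxymethoxy)-2-[4-(methoxymethoxy)phenyl]-7-[(3-methylbut-2-en-1-yl)oxy]-4H-chromen-4-one
Conditions: 17, NaH, THF, 0 °C; then 16, THF/DMF, 0 °C→rt
Reagents that add atoms: none
Why: SNAr of a 7-fluorochromone by an alkoxide; C7'' is para to C4a'' and activated through the C4'' carbonyl, the oxygens on C5'' and C8a'' are meta and do not donate to it, no phenol is free, and reversible alkoxide addition at C2'' is unproductive under anhydrous conditions.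

**Step 10**
Reactants: 18 8-[5-bromo-2-(methoxymethoxy)phenyl]-5-(methoxymethoxy)-2-[4-(methoxymethoxy)phenyl]-7-[(3-methylbut-2-en-1-yl)oxy]-4H-chromen-4-one
Product: 19 5-(methoxymethoxy)-2-[4-(methoxymethoxy)phenyl]-8-{2-(methoxymethoxy)-5-[(trimethylsilyl)ethynyl]phenyl}-7-[(3-methylbut-2-en-1-yl)oxy]-4H-chromen-4-one
Conditions: HC≡CSiMe3, Pd(PhCN)2Cl2 (cat.), P(t-Bu)3 (cat.), CuI (cat.), i-Pr2NH, dioxane, rt
Reagents that add atoms: ethynyltrimethylsilane, C#C[Si](C)(C)C
Why: Sonogashira coupling; this catalyst couples electron-rich aryl bromides at room temperature, and the low temperature and hindered amine give the prenyl ether little chance to ionise on palladium.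

**Step 11**
Reactants: 19 5-(methoxymethoxy)-2-[4-(methoxymethoxy)phenyl]-8-{2-(methoxymethoxy)-5-[(trimethylsilyl)ethynyl]phenyl}-7-[(3-methylbut-2-en-1-yl)oxy]-4H-chromen-4-one
Product: 20 8-[5-ethynyl-2-(methoxymethoxy)phenyl]-5-(methoxymethoxy)-2-[4-(methoxymethoxy)phenyl]-7-[(3-methylbut-2-en-1-yl)oxy]-4H-chromen-4-one
Conditions: K2CO3, MeOH/THF, rt
Reagents that add atoms: none
Why: methanolysis of the C(sp)–Si bond; acetal ethers, prenyl ether and pyranone are stable to carbonate in methanol at room temperature.

**Step 12**
Reactants: 21 benzene-1,3,5-triol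
Product: 22 2-iodobenzene-1,3,5-triol
Conditions: I2 (1 equiv), NaHCO3, THF/H2O, 0 °C
Reagents that add atoms: iodine, II
Why: electrophilic aromatic iodination of a very electron-rich phenol; the three ring positions are equivalent and stoichiometry limits the reaction to one iodine.

**Step 13**
Reactants: 22 2-iodobenzene-1,3,5-triol
Product: 23 2-iodobenzene-1,3,5-triyl triacetate
Conditions: Ac2O, pyridine, DMAP (cat.), CH2Cl2, 0 °C→rt
Reagents that add atoms: acetic anhydride, CC(=O)OC(C)=O
Why: O-acetylation; the triacetate is stable, less electron-rich and therefore better in oxidative addition, and still symmetric.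

**Step 14**
Reactants: 20 8-[5-ethynyl-2-(methoxymethoxy)phenyl]-5-(methoxymethoxy)-2-[4-(methoxymethoxy)phenyl]-7-[(3-methylbut-2-en-1-yl)oxy]-4H-chromen-4-one; 23 2-iodobenzene-1,3,5-triyl triacetate
Product: 25 8-[5-(5,7-dihydroxy-4-oxo-4H-chromen-2-yl)-2-(methoxymethoxy)phenyl]-5-(methoxymethoxy)-2-[4-(methoxymethoxy)phenyl]-7-[(3-methylbut-2-en-1-yl)oxy]-4H-chromen-4-one, via triacetoxyphenyl ynone 24 (not isolated)
Conditions: CO (1 atm), PdCl2(PPh3)2 (cat.), dppp, thiourea, Et2NH (excess), DBU, DMF, 40 °C
Reagents that add atoms: carbon monoxide, [C-]#[O+]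
Why: palladium-catalysed carbonylative annulation of an o-iodophenol acetate with a terminal alkyne: oxidative addition of 23, CO insertion and alkynylation give ynone 24; Et2NH then cleaves the acetates and, by reversible conjugate addition, steers the freed ortho phenol into 6-endo closure to the flavone rather than the 5-exo aurone; both ortho oxygens of 23 are equivalent, so one product is expected.

**Step 15**
Reactants: 25 8-[5-(5,7-dihydroxy-4-oxo-4H-chromen-2-yl)-2-(methoxymethoxy)phenyl]-5-(methoxymethoxy)-2-[4-(methoxymethoxy)phenyl]-7-[(3-methylbut-2-en-1-yl)oxy]-4H-chromen-4-one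
Product: 26 8-[5-(5,7-dihydroxy-4-oxo-4H-chromen-2-yl)-2-hydroxyphenyl]-5-hydroxy-2-(4-hydroxyphenyl)-7-[(3-methylbut-2-en-1-yl)oxy]-4H-chromen-4-one
Conditions: HCl (aq., dilute), MeOH/THF, 40 °C, monitored
Reagents that add atoms: none
Why: acid-catalysed acetal solvolysis (MOM removal); the O,O-acetals ionise much faster than the allylic aryl ether or the trisubstituted alkene is protonated, the peri acetal at O5'' going first and those at O4' and O4''' after it.

## Compound list

1 | 4-bromo-3,5-difluorophenol | Oc1cc(F)c(Br)c(F)c1 | starting material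
2 | 2-bromo-1,3-difluoro-5-(methoxymethoxy)benzene | COCOc1cc(F)c(Br)c(F)c1 | intermediate
3 | 4-bromo-2-iodophenol | Oc1ccc(Br)cc1I | starting material
4 | 4-bromo-2-iodo-1-(methoxymethoxy)benzene | COCOc1ccc(Br)cc1I | intermediate
5 | [2,6-difluoro-4-(methoxymethoxy)phenyl]magnesium chloride | COCOc1cc(F)c([Mg]Cl)c(F)c1 | intermediate
6 | [2,6-difluoro-4-(methoxymethoxy)phenyl]zinc chloride | COCOc1cc(F)c([Zn]Cl)c(F)c1 | intermediate
7 | 5'-bromo-2,6-difluoro-2',4-bis(methoxymethoxy)-1,1'-biphenyl | COCOc1cc(F)c(c(F)c1)-c1cc(Br)ccc1OCOC | intermediate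
8 | [5'-bromo-2,6-difluoro-2',4-bis(methoxymethoxy)-[1,1'-biphenyl]-3-yl]lithium | COCOc1cc(F)c(c(F)c1[Li])-c1cc(Br)ccc1OCOC | intermediate
9 | lithium 1-[5'-bromo-2,6-difluoro-2',4-bis(methoxymethoxy)-[1,1'-biphenyl]-3-yl]-1-[methoxy(methyl)amino]ethan-1-olate | CC(O[Li])(N(C)OC)c1c(OCOC)cc(F)c(c1F)-c1cc(Br)ccc1OCOC | intermediate
10 | 1-[5'-bromo-2,6-difluoro-2',4-bis(methoxymethoxy)-[1,1'-biphenyl]-3-yl]ethan-1-one | CC(=O)c1c(OCOC)cc(F)c(c1F)-c1cc(Br)ccc1OCOC | intermediate
11 | methyl 4-hydroxybenzoate | COC(=O)c1ccc(O)cc1 | starting material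
12 | methyl 4-(methoxymethoxy)benzoate | COCOc1ccc(cc1)C(=O)OC | intermediate
13 | 4-(methoxymethoxy)benzoic acid | COCOc1ccc(cc1)C(=O)O | intermediate
14 | (1H-imidazol-1-yl)[4-(methoxymethoxy)phenyl]methanone | COCOc1ccc(cc1)C(=O)n1ccnc1 | intermediate
15 | 1-[5'-bromo-2,6-difluoro-2',4-bis(methoxymethoxy)-[1,1'-biphenyl]-3-yl]-3-[4-(methoxymethoxy)phenyl]propane-1,3-dione | COCOc1ccc(cc1)C(=O)CC(=O)c1c(OCOC)cc(F)c(c1F)-c1cc(Br)ccc1OCOC | intermediate
16 | 8-[5-bromo-2-(methoxymethoxy)phenyl]-7-fluoro-5-(methoxymethoxy)-2-[4-(methoxymethoxy)phenyl]-4H-chromen-4-one | COCOc1ccc(cc1)-c1cc(=O)c2c(OCOC)cc(F)c(-c3cc(Br)ccc3OCOC)c2o1 | intermediate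
17 | 3-methylbut-2-en-1-ol | CC(C)=CCO | starting material
18 | 8-[5-bromo-2-(methoxymethoxy)phenyl]-5-(methoxymethoxy)-2-[4-(methoxymethoxy)phenyl]-7-[(3-methylbut-2-en-1-yl)oxy]-4H-chromen-4-one | COCOc1ccc(cc1)-c1cc(=O)c2c(OCOC)cc(OCC=C(C)C)c(-c3cc(Br)ccc3OCOC)c2o1 | intermediate
19 | 5-(methoxymethoxy)-2-[4-(methoxymethoxy)phenyl]-8-{2-(methoxymethoxy)-5-[(trimethylsilyl)ethynyl]phenyl}-7-[(3-methylbut-2-en-1-yl)oxy]-4H-chromen-4-one | COCOc1ccc(cc1)-c1cc(=O)c2c(OCOC)cc(OCC=C(C)C)c(-c3cc(C#C[Si](C)(C)C)ccc3OCOC)c2o1 | intermediate
20 | 8-[5-ethynyl-2-(methoxymethoxy)phenyl]-5-(methoxymethoxy)-2-[4-(methoxymethoxy)phenyl]-7-[(3-methylbut-2-en-1-yl)oxy]-4H-chromen-4-one | COCOc1ccc(cc1)-c1cc(=O)c2c(OCOC)cc(OCC=C(C)C)c(-c3cc(C#C)ccc3OCOC)c2o1 | intermediate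
21 | benzene-1,3,5-triol | Oc1cc(O)cc(O)c1 | starting material
22 | 2-iodobenzene-1,3,5-triol | Oc1cc(O)c(I)c(O)c1 | intermediate
23 | 2-iodobenzene-1,3,5-triyl triacetate | CC(=O)Oc1cc(OC(C)=O)c(I)c(OC(C)=O)c1 | intermediate
24 | 2-(3-{4-(methoxymethoxy)-3-[5-(methoxymethoxy)-2-(4-(methoxymethoxy)phenyl)-7-((3-methylbut-2-en-1-yl)oxy)-4-oxo-4H-chromen-8-yl]phenyl}prop-2-ynoyl)benzene-1,3,5-triyl triacetate | CC(=O)Oc1cc(OC(C)=O)c(C(=O)C#Cc2ccc(OCOC)c(c2)-c2c(OCC=C(C)C)cc(OCOC)c3c(=O)cc(oc23)-c2ccc(OCOC)cc2)c(OC(C)=O)c1 | intermediate
25 | 8-[5-(5,7-dihydroxy-4-oxo-4H-chromen-2-yl)-2-(methoxymethoxy)phenyl]-5-(methoxymethoxy)-2-[4-(methoxymethoxy)phenyl]-7-[(3-methylbut-2-en-1-yl)oxy]-4H-chromen-4-one | CC(C)=CCOc1cc(OCOC)c2c(=O)cc(-c3ccc(OCOC)cc3)oc2c1-c1cc(-c2cc(=O)c3c(O)cc(O)cc3o2)ccc1OCOC | intermediate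
26 | 8-[5-(5,7-dihydroxy-4-oxo-4H-chromen-2-yl)-2-hydroxyphenyl]-5-hydroxy-2-(4-hydroxyphenyl)-7-[(3-methylbut-2-en-1-yl)oxy]-4H-chromen-4-one | CC(C)=CCOc1cc(O)c2c(=O)cc(-c3ccc(O)cc3)oc2c1-c1cc(-c2cc(=O)c3c(O)cc(O)cc3o2)ccc1O | target

## Step count and least certain steps

Total step count: 15. Longest linear sequence: 10 steps (steps 1, 3, 4, 7, 8, 9, 10, 11, 14, 15).

**Step 8 (key step).**
- What may go wrong: the aroyl carbonyl at C4'' is flanked by fluorine and an acetal ether and is twisted out of the ring plane, so it activates C8a'' less than in a simple 2-fluorobenzoyl diketone. If closure is slow, retro-Claisen cleavage by moist carbonate and intermolecular attack of a second enolate on the para C7''–F gain ground.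
- Fallback: it sets out from 10 and returns at 16. Aldol addition of the lithium enolate of 10 (LiN(SiMe3)2, THF, −78 °C) to commercial 4-(methoxymethoxy)benzaldehyde should give the racemic β-hydroxy ketone F1. Its sodium alkoxide (NaH, THF, 0 °C), a much stronger oxygen nucleophile than a diketonate, closes onto C8a'' to the racemic 7''-fluoroflavanone F2. Dehydrogenation with DDQ in dioxane then gives 16.

**Step 9.**
- What may go wrong: the hindered C7'', activated only through a vinylogous ester carbonyl, may react slowly, and alkoxide addition at C2'' followed by opening of the pyranone then competes.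
- Fallback: it sets out from 16 and returns at 18, and brings the prenyl group in as an electrophile. Acetohydroxamic acid and K2CO3 in DMSO at 80 °C displace the fluorine to the O-aryl hydroxamate F3 (not isolated), which fragments in a Lossen-type step to the 7''-phenol F4. F4 has O7'' as its only free hydroxyl and is alkylated with 1-bromo-3-methylbut-2-ene and K2CO3 in acetone.

**Step 14.**
- What may go wrong: 5-exo closure to an aurone, direct alkynylation without CO uptake, capture of the acylpalladium by Et2NH as an amide, early deacetylation that leaves an arene too electron-rich for oxidative addition, or transfer of the prenyl group to the amine through an allylpalladium species.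
- Fallback: it sets out from 20 and 21 and returns at 26. Exhaustive protection of 21 (NaH, MOMCl, DMF) gives 1,3,5-tris(methoxymethoxy)benzene F5. Lithiation between two acetal ethers (n-BuLi, THF) and I2 give 2-iodo-1,3,5-tris(methoxymethoxy)benzene F6. Carbonylative Sonogashira coupling of 20 with F6 (CO, PdCl2(PPh3)2, Et3N, THF) gives the ynone F7, which has no free phenol and meets no secondary amine, so neither aurone closure nor amide formation is possible. The final acid treatment removes the six acetal groups, and the freed ortho phenol adds 6-endo to the ynone to give 26.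

**Step 15.**
- What may go wrong: acid-induced ionisation or hydration of the prenyl ether while the two ordinary aryl acetal ethers at O4' and O4''' are still being cleaved.
- Fallback: it sets out from 25 and returns at 26 without protic acid. Me3SiOTf with 2,2'-bipyridyl in CH2Cl2 at 0 °C exchanges each aryl O–CH2OMe for O–SiMe3, the methoxymethyl cation being taken up by the bipyridyl, and silylates the two free phenols as well. This gives the pentakis(trimethylsilyl) ether F8, which is hydrolysed to 26 by water and methanol on work-up.

## Further compounds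

F1 | step 8 | 1-[5'-bromo-2,6-difluoro-2',4-bis(methoxymethoxy)-[1,1'-biphenyl]-3-yl]-3-hydroxy-3-[4-(methoxymethoxy)phenyl]propan-1-one (racemic) | COCOc1ccc(cc1)C(O)CC(=O)c1c(OCOC)cc(F)c(c1F)-c1cc(Br)ccc1OCOC
F2 | step 8 | 8-[5-bromo-2-(methoxymethoxy)phenyl]-7-fluoro-5-(methoxymethoxy)-2-[4-(methoxymethoxy)phenyl]chroman-4-one (racemic) | COCOc1ccc(cc1)C1CC(=O)c2c(OCOC)cc(F)c(-c3cc(Br)ccc3OCOC)c2O1
F3 | step 9 | N-({8-[5-bromo-2-(methoxymethoxy)phenyl]-5-(methoxymethoxy)-2-[4-(methoxymethoxy)phenyl]-4-oxo-4H-chromen-7-yl}oxy)acetamide | COCOc1ccc(cc1)-c1cc(=O)c2c(OCOC)cc(ONC(C)=O)c(-c3cc(Br)ccc3OCOC)c2o1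
F4 | step 9 | 8-[5-bromo-2-(methoxymethoxy)phenyl]-7-hydroxy-5-(methoxymethoxy)-2-[4-(methoxymethoxy)phenyl]-4H-chromen-4-one | COCOc1ccc(cc1)-c1cc(=O)c2c(OCOC)cc(O)c(-c3cc(Br)ccc3OCOC)c2o1
F5 | step 14 | 1,3,5-tris(methoxymethoxy)benzene | COCOc1cc(OCOC)cc(OCOC)c1
F6 | step 14 | 2-iodo-1,3,5-tris(methoxymethoxy)benzene | COCOc1cc(OCOC)c(I)c(OCOC)c1
F7 | step 14 | 8-{2-(methoxymethoxy)-5-[3-oxo-3-(2,4,6-tris(methoxymethoxy)phenyl)prop-1-yn-1-yl]phenyl}-5-(methoxymethoxy)-2-[4-(methoxymethoxy)phenyl]-7-[(3-methylbut-2-en-1-yl)oxy]-4H-chromen-4-one | COCOc1cc(OCOC)c(C(=O)C#Cc2ccc(OCOC)c(c2)-c2c(OCC=C(C)C)cc(OCOC)c3c(=O)cc(oc23)-c2ccc(OCOC)cc2)c(OCOC)c1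
F8 | step 15 | pentakis(trimethylsilyl) ether of 26 (silyl groups on O5, O7, O4', O5'' and O4''') | CC(C)=CCOc1cc(O[Si](C)(C)C)c2c(=O)cc(-c3ccc(O[Si](C)(C)C)cc3)oc2c1-c1cc(-c2cc(=O)c3c(O[Si](C)(C)C)cc(O[Si](C)(C)C)cc3o2)ccc1O[Si](C)(C)C
A1 | alternative 1 | 3-(methoxymethoxy)cyclobut-2-en-1-one | O=C1CC(OCOC)=C1
A2 | alternative 1 | {[5-bromo-2-(methoxymethoxy)phenyl]ethynyloxy}tri(propan-2-yl)silane | COCOc1ccc(Br)cc1C#CO[Si](C(C)C)(C(C)C)C(C)C
A3 | alternative 1 | 2-[5-bromo-2-(methoxymethoxy)phenyl]-5-(methoxymethoxy)-3-[tri(propan-2-yl)silyloxy]phenol | COCOc1cc(O)c(-c2cc(Br)ccc2OCOC)c(O[Si](C(C)C)(C(C)C)C(C)C)c1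
A4 | alternative 2 | 8-[3-(tert-butyldimethylsilyloxy)buta-1,3-dien-2-yl]-5-(methoxymethoxy)-2-[4-(methoxymethoxy)phenyl]-7-[(3-methylbut-2-en-1-yl)oxy]-4H-chromen-4-one | CC(C)=CCOc1cc(OCOC)c2c(=O)cc(-c3ccc(OCOC)cc3)oc2c1C(=C)C(=C)O[Si](C)(C)C(C)(C)C
A5 | alternative 2 | 2-ethynyl-5,7-bis(methoxymethoxy)-4H-chromen-4-one | C#Cc1cc(=O)c2c(OCOC)cc(OCOC)cc2o1
A6 | alternative 2 | 3',8''-biflavone with tert-butyldimethylsilyl ether at O4', prenyl ether at O7'' and methoxymethyl ethers at O5, O7, O5'' and O4''' | CC(C)=CCOc1cc(OCOC)c2c(=O)cc(-c3ccc(OCOC)cc3)oc2c1-c1cc(-c2cc(=O)c3c(OCOC)cc(OCOC)cc3o2)ccc1O[Si](C)(C)C(C)(C)C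
A7 | alternative 3 | methyl 4-{5-[5,7-bis(methoxymethoxy)-4-oxo-4H-chromen-2-yl]-2-(methoxymethoxy)phenyl}-4-{6-[4-(methoxymethoxy)phenyl]-4-oxo-4H-pyran-2-yl}-3-oxobutanoate | COC(=O)CC(=O)C(c1cc(=O)cc(o1)-c1ccc(OCOC)cc1)c1cc(ccc1OCOC)-c1cc(=O)c2c(OCOC)cc(OCOC)cc2o1
A8 | alternative 3 | 5'',7''-dihydroxy-3',8''-biflavone with methoxymethyl ethers at O5, O7, O4' and O4''' | Oc1cc(O)c2c(=O)cc(-c3ccc(OCOC)cc3)oc2c1-c1cc(-c2cc(=O)c3c(OCOC)cc(OCOC)cc3o2)ccc1OCOC
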